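**Plan**

1. In germacrane numbering the target carries oxygen on C6 and C9, 1,4 to each other across C7–C8, and the C14 ester carbon on C10. The carbons C5–C10 therefore map onto the ring of benzoate ipso,ortho-dihydrodiol (diene C6=C7–C8=C9, diol carbons C5 and C10).
2. Retrosynthetic cuts, last bond first: C11=C13 (unmasking); C1=C10 (ring-closing metathesis, ten-membered ring); the C2–O–C3 epoxide (directed epoxidation); C3–C4 (Stille); C4=C5 (iodo-olefination); C5–C10 (glycol cleavage, back to the six-membered template); C12 (carbonylation, γ-lactone); the C8–O and C9–O acyl bonds; C7–C11 (epoxide opening); C6–O and C9–O (singlet oxygen).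
3. Forward ring order: dioxolane-protected cyclohexadiene → 2,3-dioxabicyclo[2.2.2]octene → epoxide plus a temporary C6–O–C14 bridged lactone → trans-fused α-methylene γ-lactone → template ring cut at C5–C10 → C1–C4 joined as a two-carbon iodo-olefin and a three-carbon stannane → ten-membered carbocycle closed last.
4. Stereochemistry: the dioxygenase sets C5/C10, whose acetonide steers singlet oxygen to set C6 and C9; C7 comes from trans-diaxial epoxide opening and C8 from one SN2 inversion; C2/C3 and the epoxy acid come from D-tartrate-controlled epoxidations and the 2-methylbutanoate from (R)-2-methylbutanoic acid; C4=C5 comes from a Z-selective Wittig reaction and C1=C10 from the ring closure.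

Key step: step 4

Remark: germacrane numbering is used (ring C1–C10, lactone carbons C11–C13, C14 = ester carbon on C10, C15 = methyl on C4); in the six-membered template C5–C10, β is the face that carries C14 and α the face of the C5 and C10 oxygens; the side-chain acids are taken as written in the target, (R)-2-methylbutanoate and (2S,3S)-2,3-epoxy-2-methylbutanoate.

**Route**

Step 1
Reactants: 1 benzoic acid; 2 dioxygen
Product: 3 (1S,2R)-1,2-dihydroxycyclohexa-3,5-diene-1-carboxylic acid
Conditions: whole cells of Ralstonia eutropha B9, aerated mineral medium with fructose, pH 7, 30 °C; acidify to pH 3, extract (EtOAc)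
Reagents that add atoms: none
Why: The benzoate 1,2-dioxygenase of this mutant, which lacks the diol dehydrogenase, adds both atoms of O2 to the same face of the ipso and ortho carbons (enzymatic arene cis-dihydroxylation), which sets C10 as 1S and C5 as 2R.

Step 2
Reactants: 3 dihydrodiol acid
Product: 4 (3aS,7aR)-2,2-dimethyl-3a,7a-dihydro-1,3-benzodioxole-3a-carboxylic acid (5α,10α-acetonide)
Conditions: 2,2-dimethoxypropane, TsOH (cat.), acetone, 0 °C to rt
Reagents that add atoms: 2,2-dimethoxypropane, COC(C)(C)OC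
Why: Acid-catalysed transketalisation (acetonide formation) ties the cis-diol into a dioxolane on the α-face, which removes the free hydroxyls that invite dehydration to the arene and will later shield that face.

Step 3
Reactants: 4 acetonide acid
Product: 5 methyl (3aS,7aR)-2,2-dimethyl-3a,7a-dihydro-1,3-benzodioxole-3a-carboxylate
Conditions: MeI, K2CO3, DMF, rt
Reagents that add atoms: iodomethane, CI
Why: SN2 alkylation of the potassium carboxylate (O-methylation) forms the methyl ester without the acid that would aromatise the dihydroarene, and no stereocentre is touched.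

Step 4
Reactants: 5 methyl ester acetonide; 2 dioxygen
Product: 6 methyl 6β,9β-epidioxy-5α,10α-(isopropylidenedioxy)cyclohex-7-ene-10β-carboxylate (2,3-dioxabicyclo[2.2.2]octene; peroxide bridge anti to the acetonide)
Conditions: O2, tetraphenylporphyrin (cat.), CH2Cl2, visible light, −20 °C
Reagents that add atoms: none
Why: Visible light excites the porphyrin, which sensitises triplet oxygen to singlet oxygen, and this adds suprafacially to the ring-held s-cis diene C6=C7–C8=C9 in a concerted [4+2] cycloaddition that forms the C6–O and C9–O bonds and moves the alkene to C7=C8. The closest known reaction type is the singlet-oxygen endoperoxidation of arene cis-dihydrodiol acetonides. The one new ring, the six-membered 1,2-dioxine of the dioxabicyclo[2.2.2]octene, is closed by the cycloaddition itself, with the peroxide bridging C6 and C9 across the carbocycle. C6 and C9 are both set by the face of approach: the cis-fused dioxolane on C5 and C10 covers the α-face, so oxygen adds to the β-face, the two C–O bonds come out cis to each other and trans to the acetonide, and the absolute sense is that of the enzymatic diol. The step needs π-facial selectivity and preference for [4+2] addition over the ene reaction and over aromatisation; the acetonide secures the first, and the locked s-cis diene together with low temperature and the absence of acid secures the second.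

Step 5
Reactants: 6 endoperoxide
Product: 7 methyl 6β,9β-dihydroxy-5α,10α-(isopropylidenedioxy)cyclohex-7-ene-10β-carboxylate
Conditions: thiourea, MeOH, rt
Reagents that add atoms: none
Why: Thiourea reduces only the O–O bond (endoperoxide reduction), so the two C–O bonds and the C6 and C9 configurations made in step 4 are kept in the cis-1,4-diol.

Step 6
Reactants: 7 ene-diol
Product: 8 methyl 7β,8β-epoxy-6β,9β-dihydroxy-5α,10α-(isopropylidenedioxy)cyclohexane-10β-carboxylate
Conditions: m-CPBA, CH2Cl2, 0 °C
Reagents that add atoms: 3-chloroperoxybenzoic acid, OOC(=O)c1cccc(Cl)c1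
Why: Henbest epoxidation: both allylic hydroxyls hydrogen-bond the peracid on the β-face while the acetonide covers the α-face, so the new C7 and C8 stereocentres carry the epoxide oxygen cis to the C6 and C9 hydroxyls.

Step 7
Reactants: 8 epoxy diol
Product: 9 7β,8β-epoxy-9β-hydroxy-5α,10α-(isopropylidenedioxy)cyclohexane-10β-carboxylic acid 14→6β lactone (6-oxabicyclo[3.2.1]octan-7-one)
Conditions: DBU (0.2 equiv), toluene, 4 Å MS, 80 °C
Reagents that add atoms: none
Why: Base-catalysed intramolecular transesterification (lactonisation) can involve only the C6 hydroxyl, which is cis-1,3 to C14, and with methanol taken up by the sieves it should give the bridged lactone, which protects O6, leaves O9 free and locks the carbocycle in the chair that has C6–O and C10–C14 axial.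

Step 8
Reactants: 9 bridged epoxy lactone
Product: 10 8β,9β-dihydroxy-5α,10α-(isopropylidenedioxy)-7α-[(trimethylsilyl)ethynyl]cyclohexane-10β-carboxylic acid 14→6β lactone
Conditions: LiC≡CSiMe3, Et2AlCl, toluene, 0 °C; then 9, 0 °C to rt; aqueous Rochelle salt
Reagents that add atoms: diethyl[(trimethylsilyl)ethynyl]aluminium, CC[Al](CC)C#C[Si](C)(C)C
Why: Epoxide opening by an alkynylalane follows the Fürst–Plattner rule: in the locked chair only attack at C7 from the α-face gives the trans-diaxial product, the aluminium alkoxide of the cis C9 hydroxyl activates the epoxide oxygen, and the SN2 inversion places the alkyne 7α and leaves the C8 hydroxyl β, while the alane does not add to the lactone carbonyl.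

Step 9
Reactants: 10 alkynyl diol; 11 (R)-2-methylbutanoic acid
Product: 14 9β-O-[(R)-2-methylbutanoyl] ester of 10 (8β-hydroxyl free), via (R)-2-methylbutanoyl chloride 12 (not isolated), via C8/C9 dibutylstannylene acetal 13 (not isolated)
Conditions: (a) 11, (COCl)2, DMF (cat.), CH2Cl2, 0 °C to rt, concentrate; (b) 10, Bu2SnO, toluene, reflux (−H2O); (c) 12, toluene, 0 °C to rt
Reagents that add atoms: none
Why: Stannylene-acetal-directed monoacylation of the cis-diol puts the acyl group on the equatorial C9 oxygen and not on the axial C8 oxygen, and acylation by the acid chloride without an amine base avoids ketene formation, so the α-stereocentre of the acid is kept.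

Step 10
Reactants: 15 methyl (Z)-2-methylbut-2-enoate (methyl angelate)
Product: 16 (Z)-2-methylbut-2-en-1-ol
Conditions: DIBAL-H, CH2Cl2, −78 to 0 °C
Reagents that add atoms: none
Why: DIBAL-H reduces the conjugated ester to the allylic alcohol (1,2-reduction) without isomerising the Z-alkene.

Step 11
Reactants: 16 (Z)-allylic alcohol
Product: 17 [(2R,3S)-2,3-dimethyloxiran-2-yl]methanol
Conditions: Ti(OiPr)4 (10 mol %), D-(−)-diisopropyl tartrate (12 mol %), t-BuOOH, 4 Å MS, CH2Cl2, −20 °C
Reagents that add atoms: tert-butyl hydroperoxide, CC(C)(C)OO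
Why: Sharpless asymmetric epoxidation: with D-(−)-tartrate the titanium-bound peroxide is delivered to the face of the Z-allylic alcohol that gives the 2R,3S epoxy alcohol, and the Z-geometry of the alkene fixes the future carboxyl cis to the C3 methyl.

Step 12
Reactants: 17 epoxy alcohol
Product: 18 (2S,3S)-2,3-dimethyloxirane-2-carboxylic acid
Conditions: RuCl3·xH2O (cat.), NaIO4, CCl4–MeCN–H2O, 0 °C to rt
Reagents that add atoms: water, O
Why: RuO4 generated from RuCl3 and NaIO4 oxidises the primary alcohol through the aldehyde hydrate to the acid (Sharpless oxidation) without opening the epoxide, so both centres are unchanged and become 2S,3S only through the change in priorities.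

Step 13
Reactants: 14 C9 ester with free 8β-hydroxyl; 18 epoxy acid
Product: 20 8α-O-[(2S,3S)-2,3-dimethyloxirane-2-carbonyl] 9β-O-[(R)-2-methylbutanoyl] 7α-[(trimethylsilyl)ethynyl] bridged lactone acetonide, via C8 triflate 19 (not isolated)
Conditions: (a) Tf2O, pyridine, CH2Cl2, −30 to 0 °C, cold aqueous work-up; (b) 18 (1.5 equiv), Cs2CO3 (0.75 equiv), 18-crown-6 (cat.), DMF, 0 °C to rt
Reagents that add atoms: none
Why: Triflation then SN2 displacement by the caesium carboxylate (the triflate inversion used for cyclitols): the axial C8 triflate is attacked from the α-face beside the slim alkyne, the cis C9 ester cannot give anchimeric assistance, and the inversion both sets the 8α-oxygen and installs the epoxy ester.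

Step 14
Reactants: 20 diester lactone
Product: 21 methyl 7α-ethynyl-6β-hydroxy-5α,10α-(isopropylidenedioxy)-8α-{[(2S,3S)-2,3-dimethyloxiran-2-yl]carbonyloxy}-9β-{[(2R)-2-methylbutanoyl]oxy}cyclohexane-10β-carboxylate
Conditions: K2CO3 (0.2 equiv), MeOH, 0 °C
Reagents that add atoms: methanol, CO
Why: Base-catalysed transesterification with methanol should open the strained bridged lactone, whose carbonyl is activated by the α-oxygen on C10, faster than it touches the two hindered secondary esters, and methoxide also cleaves the alkynyl C–Si bond (protodesilylation), returning the C14 methyl ester, the free C6 hydroxyl and the terminal alkyne.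

Step 15
Reactants: 21 hydroxy alkyne
Product: 22 trans-fused α-methylene γ-lactone (O6–C12(=O)–C11(=C13H2)–C7) carrying the 8α-epoxy ester, the 9β-(R)-2-methylbutanoate, the 5α,10α-acetonide and the C14 methyl ester
Conditions: PdI2 (5 mol %), PBu3 (10 mol %), CO (7 bar), MeCN, 70 °C
Reagents that add atoms: carbon monoxide, [C-]#[O+]
Why: Palladium-catalysed cyclocarbonylation of a trans-2-ethynylcyclohexanol: the alkoxycarbonylpalladium formed from the C6 hydroxyl and CO adds across the alkyne in a 5-exo sense and protonolysis gives the exocyclic methylene, the trans ring fusion following from the C6 and C7 configurations already in place.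

Step 16
Reactants: 22 α-methylene lactone
Product: 23 13-(phenylsulfonyl)-11,13-dihydro derivative of 22 (both C11 epimers)
Conditions: PhSO2Na, AcOH, DMF, rt
Reagents that add atoms: sodium benzenesulfinate, [Na+].[O-]S(=O)c1ccccc1
Why: Conjugate (sulfa-Michael) addition of benzenesulfinate masks the exocyclic alkene as a sulfone that is inert to oxidants and to the metathesis catalyst, since the free methylene would otherwise offer an eight-membered ring closure in step 27; the new C11 centre is not controlled because step 28 removes it.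

Step 17
Reactants: 23 sulfone acetonide
Product: 25 5,10-seco aldehyde keto ester (C5 formyl on C6; C10 ketone of the methyl α-keto ester; sulfone-masked 6,12-lactone; C6 to C9 as in the target), via C5/C10 diol 24 (not isolated)
Conditions: (a) TFA–H2O 9:1, 0 °C, evaporate; (b) NaIO4, THF–pH 7 buffer, 0 °C to rt; used at once
Reagents that add atoms: none
Why: Acid hydrolysis of the acetonide then Malaprade glycol cleavage of the cis-diol by periodate cuts C5–C10, leaving C5 as the aldehyde and C10 as the ketone of the α-keto ester with C6 to C9 untouched.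

Step 18
Reactants: 25 aldehyde keto ester
Product: 26 (4Z)-4-iodo-4-ene: C5H=C4(I)CH3 with iodine cis to C6, keto ester and all other groups unchanged
Conditions: EtPPh3I, n-BuLi, THF, rt; I2, −78 °C; NaHMDS, −78 °C; then 25, −78 °C
Reagents that add atoms: (1-iodoethylidene)triphenylphosphorane, CC(I)=P(c1ccccc1)(c1ccccc1)c1ccccc1
Why: Stork–Zhao-type Wittig olefination with the α-iodo ylide gives the Z-iodoalkene (iodine cis to C6) under kinetic control, and at −78 °C the aldehyde should react well before the hindered ketone or the C9–H is attacked.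

Step 19
Reactants: 27 tert-butyldimethyl(prop-2-yn-1-yloxy)silane
Product: 28 tert-butyldimethyl{[3-(tributylstannyl)prop-2-yn-1-yl]oxy}silane
Conditions: n-BuLi, THF, −78 °C; Bu3SnCl, −78 °C to rt
Reagents that add atoms: tributyltin chloride, CCCC[Sn](Cl)(CCCC)CCCC
Why: Deprotonation of the terminal alkyne and trapping of the acetylide with Bu3SnCl (stannylation) gives the alkynylstannane.

Step 20
Reactants: 28 alkynylstannane
Product: 29 tert-butyldimethyl{[(2Z)-3-(tributylstannyl)prop-2-en-1-yl]oxy}silane
Conditions: Cp2Zr(H)Cl, THF, rt; then H2O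
Reagents that add atoms: none
Why: Hydrozirconation adds H and Zr syn across the alkyne with zirconium on the tin-bearing carbon, and protonolysis of the C–Zr bond with retention leaves tin cis to the CH2O group (Z-vinylstannane).

Step 21
Reactants: 26 Z-iodoalkene; 29 Z-vinylstannane
Product: 30 (2Z,4Z)-diene C6–C5H=C4(CH3)–C3H=C2H–C1H2OTBS with the C10 keto ester unchanged
Conditions: Pd2(dba)3 (5 mol %), AsPh3 (20 mol %), CuI (10 mol %), DMF, rt, dark
Reagents that add atoms: none
Why: Stille cross-coupling proceeds with retention at both sp2 carbons, so the Z-iodide and the Z-stannane give the 2Z,4Z-diene with C3 cis to C6, and the neutral conditions spare the keto ester.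

Step 22
Reactants: 30 diene keto ester
Product: 31 C10 methylene compound (methyl acrylate unit C9–C10(=CH2)–CO2Me; the new CH2 is C1)
Conditions: Zn, CH2Br2, TiCl4 (reagent pre-formed in THF), CH2Cl2, 0 °C to rt
Reagents that add atoms: dibromomethane, BrCBr
Why: Lombardo methylenation (Zn, CH2Br2, TiCl4) converts the C10 ketone into the 1,1-disubstituted alkene under non-basic conditions, so C9 is not enolised and no ester carbonyl is attacked.

Step 23
Reactants: 31 silyl ether
Product: 32 (2Z,4Z)-dien-1-ol (free C1 hydroxyl)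
Conditions: camphorsulfonic acid (cat.), MeOH–CH2Cl2, 0 °C
Reagents that add atoms: none
Why: Acid-catalysed methanolysis of the primary allylic silyl ether (desilylation) frees the hydroxyl that directs the next step.

Step 24
Reactants: 32 dienol
Product: 33 (2R,3S)-2,3-epoxy-(4Z)-en-1-ol (cis-epoxide between C2 and C3)
Conditions: Ti(OiPr)4 (20 mol %), D-(−)-diisopropyl tartrate (24 mol %), t-BuOOH, 4 Å MS, CH2Cl2, −20 °C
Reagents that add atoms: tert-butyl hydroperoxide, CC(C)(C)OO
Why: Sharpless asymmetric epoxidation: the titanium tartrate binds the hydroxyl and so oxidises only the allylic C2=C3 alkene, with D-(−)-tartrate delivering oxygen to the face that gives the 2R,3S cis-epoxide (reagent control), while the C4=C5 alkene and the electron-poor C10 methylene are left.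

Step 25
Reactants: 33 epoxy alcohol
Product: 34 (2S,3S)-2,3-epoxy aldehyde (C1 formyl on the oxirane)
Conditions: Dess–Martin periodinane, pyridine, CH2Cl2, 0 °C to rt
Reagents that add atoms: none
Why: Dess–Martin oxidation takes the primary epoxy alcohol to the aldehyde under buffered conditions that neither open the epoxide nor epimerise C2.

Step 26
Reactants: 34 epoxy aldehyde
Product: 35 vinyl epoxide (H2C=C1H–C2, cis-2,3-epoxide, 4Z-alkene) with the C10 methylene ester; diene for ring closure
Conditions: MePPh3Br, KHMDS, THF, 0 °C; then 34, −78 to −20 °C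
Reagents that add atoms: methylenetriphenylphosphorane, C=P(c1ccccc1)(c1ccccc1)c1ccccc1
Why: Wittig methylenation of the epoxy aldehyde at low temperature gives the vinyl epoxide, the aldehyde being far more reactive toward the ylide than any other group present.

Step 27
Reactants: 35 diene
Product: 36 13-(phenylsulfonyl)-11,13-dihydro derivative of the target (ten-membered ring closed, 1(10)E,4Z; both C11 epimers)
Conditions: second-generation Hoveyda–Grubbs catalyst (15 mol %), CH2Cl2 (0.5 mM), 40 °C
Reagents that add atoms: none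
Why: Ring-closing olefin metathesis: the catalyst loads at the monosubstituted C1 alkene, the cis-epoxide and the Z-alkene turn the chain toward the C10 methylene, the masked lactone offers no competing alkene, and the bent ten-membered ring should take the new trisubstituted alkene with C2 cis to C9, which is the 1(10)E geometry of the target.

Step 28
Reactants: 36 sulfone
Product: 37 target CNP0485260.1, (2R,3S,6R,7S,8S,9S)-2,3-epoxy-8-[(2S,3S)-2,3-dimethyloxirane-2-carbonyloxy]-9-[(2R)-2-methylbutanoyloxy]-14-methoxy-14-oxogermacra-1(10)E,4Z,11(13)-trien-6,12-olide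
Conditions: DBU (1.1 equiv), CH2Cl2, −20 to 0 °C
Reagents that add atoms: none
Why: E1cB elimination of benzenesulfinate from the β-sulfonyl lactone (retro-sulfa-Michael) restores the C11=C13 methylene under conditions mild enough for the vinyl epoxide and the esters.

**Compound list**

1 | benzoic acid | OC(=O)c1ccccc1 | starting material
2 | dioxygen | O=O | starting material
3 | (1S,2R)-1,2-dihydroxycyclohexa-3,5-diene-1-carboxylic acid | OC(=O)[C@@]1(O)[C@H](O)C=CC=C1 | intermediate
4 | (3aS,7aR)-2,2-dimethyl-3a,7a-dihydro-1,3-benzodioxole-3a-carboxylic acid | OC(=O)[C@@]12OC(C)(C)O[C@@H]1C=CC=C2 | intermediate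
5 | methyl (3aS,7aR)-2,2-dimethyl-3a,7a-dihydro-1,3-benzodioxole-3a-carboxylate | COC(=O)[C@@]12OC(C)(C)O[C@@H]1C=CC=C2 | intermediate
6 | methyl 6β,9β-epidioxy-5α,10α-(isopropylidenedioxy)cyclohex-7-ene-10β-carboxylate (endoperoxide) | COC(=O)[C@@]12OC(C)(C)O[C@@H]1[C@@H]3C=C[C@H]2OO3 | intermediate
7 | methyl 6β,9β-dihydroxy-5α,10α-(isopropylidenedioxy)cyclohex-7-ene-10β-carboxylate | COC(=O)[C@@]12OC(C)(C)O[C@@H]1[C@@H](O)C=C[C@H]2O | intermediate
8 | methyl 7β,8β-epoxy-6β,9β-dihydroxy-5α,10α-(isopropylidenedioxy)cyclohexane-10β-carboxylate | COC(=O)[C@@]12OC(C)(C)O[C@@H]1[C@@H](O)[C@H]3O[C@H]3[C@H]2O | intermediate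
9 | 7β,8β-epoxy-9β-hydroxy-5α,10α-(isopropylidenedioxy)cyclohexane-10β-carboxylic acid 14→6β lactone | O=C1O[C@H]2[C@H]3O[C@H]3[C@@H](O)[C@@]14OC(C)(C)O[C@H]24 | intermediate
10 | 8β,9β-dihydroxy-5α,10α-(isopropylidenedioxy)-7α-[(trimethylsilyl)ethynyl]cyclohexane-10β-carboxylic acid 14→6β lactone | O=C1O[C@H]2[C@H](C#C[Si](C)(C)C)[C@@H](O)[C@@H](O)[C@@]14OC(C)(C)O[C@H]24 | intermediate
11 | (R)-2-methylbutanoic acid | OC(=O)[C@H](C)CC | starting material
12 | (R)-2-methylbutanoyl chloride | ClC(=O)[C@H](C)CC | intermediate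
13 | 8β,9β-O-dibutylstannylene acetal of 10 | O=C1O[C@H]2[C@H](C#C[Si](C)(C)C)[C@H]3O[Sn](CCCC)(CCCC)O[C@H]3[C@@]14OC(C)(C)O[C@H]24 | intermediate
14 | 9β-O-[(R)-2-methylbutanoyl] ester of 10 (8β-hydroxyl free) | O=C1O[C@H]2[C@H](C#C[Si](C)(C)C)[C@@H](O)[C@@H](OC(=O)[C@H](C)CC)[C@@]14OC(C)(C)O[C@H]24 | intermediate
15 | methyl (Z)-2-methylbut-2-enoate | C/C=C(/C)C(=O)OC | starting material
16 | (Z)-2-methylbut-2-en-1-ol | C/C=C(/C)CO | intermediate
17 | [(2R,3S)-2,3-dimethyloxiran-2-yl]methanol | OC[C@@]1(C)O[C@H]1C | intermediate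
18 | (2S,3S)-2,3-dimethyloxirane-2-carboxylic acid | OC(=O)[C@@]1(C)O[C@H]1C | intermediate
19 | 8β-trifluoromethanesulfonate of 14 | O=C1O[C@H]2[C@H](C#C[Si](C)(C)C)[C@@H](OS(=O)(=O)C(F)(F)F)[C@@H](OC(=O)[C@H](C)CC)[C@@]14OC(C)(C)O[C@H]24 | intermediate
20 | 8α-O-[(2S,3S)-2,3-dimethyloxirane-2-carbonyl] 9β-O-[(R)-2-methylbutanoyl] 7α-[(trimethylsilyl)ethynyl] bridged lactone acetonide | O=C1O[C@H]2[C@H](C#C[Si](C)(C)C)[C@H](OC(=O)[C@@]3(C)O[C@H]3C)[C@@H](OC(=O)[C@H](C)CC)[C@@]14OC(C)(C)O[C@H]24 | intermediate
21 | methyl 7α-ethynyl-6β-hydroxy-5α,10α-(isopropylidenedioxy)-8α-{[(2S,3S)-2,3-dimethyloxiran-2-yl]carbonyloxy}-9β-{[(2R)-2-methylbutanoyl]oxy}cyclohexane-10β-carboxylate | COC(=O)[C@@]12OC(C)(C)O[C@@H]1[C@@H](O)[C@H](C#C)[C@H](OC(=O)[C@@]3(C)O[C@H]3C)[C@H]2OC(=O)[C@H](C)CC | intermediate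
22 | trans-fused α-methylene γ-lactone (6β-O, 7α-C) with 8α-epoxy ester, 9β-(R)-2-methylbutanoate, 5α,10α-acetonide and C14 methyl ester | COC(=O)[C@@]12OC(C)(C)O[C@@H]1[C@H]3OC(=O)C(=C)[C@@H]3[C@H](OC(=O)[C@@]4(C)O[C@H]4C)[C@H]2OC(=O)[C@H](C)CC | intermediate
23 | 13-(phenylsulfonyl)-11,13-dihydro derivative of 22 (C11 epimers) | COC(=O)[C@@]12OC(C)(C)O[C@@H]1[C@H]3OC(=O)C(CS(=O)(=O)c4ccccc4)[C@@H]3[C@H](OC(=O)[C@@]5(C)O[C@H]5C)[C@H]2OC(=O)[C@H](C)CC | intermediate
24 | 5α,10α-diol obtained from 23 by loss of the acetonide | COC(=O)[C@@]1(O)[C@H](O)[C@H]2OC(=O)C(CS(=O)(=O)c3ccccc3)[C@@H]2[C@H](OC(=O)[C@@]4(C)O[C@H]4C)[C@H]1OC(=O)[C@H](C)CC | intermediate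
25 | 5,10-seco aldehyde keto ester (C5 formyl, C10 ketone of the methyl α-keto ester, sulfone-masked 6,12-lactone, C6 to C9 as in the target) | O=C[C@H]1OC(=O)C(CS(=O)(=O)c2ccccc2)[C@@H]1[C@H](OC(=O)[C@@]3(C)O[C@H]3C)[C@@H](OC(=O)[C@H](C)CC)C(=O)C(=O)OC | intermediate
26 | (4Z)-4-iodo-4-ene analogue of 25 (C5H=C4(I)CH3, iodine cis to C6) | C/C(I)=C/[C@H]1OC(=O)C(CS(=O)(=O)c2ccccc2)[C@@H]1[C@H](OC(=O)[C@@]3(C)O[C@H]3C)[C@@H](OC(=O)[C@H](C)CC)C(=O)C(=O)OC | intermediate
27 | tert-butyldimethyl(prop-2-yn-1-yloxy)silane | C#CCO[Si](C)(C)C(C)(C)C | starting material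
28 | tert-butyldimethyl{[3-(tributylstannyl)prop-2-yn-1-yl]oxy}silane | CCCC[Sn](CCCC)(CCCC)C#CCO[Si](C)(C)C(C)(C)C | intermediate
29 | tert-butyldimethyl{[(2Z)-3-(tributylstannyl)prop-2-en-1-yl]oxy}silane | CCCC[Sn](CCCC)(CCCC)/C=C\CO[Si](C)(C)C(C)(C)C | intermediate
30 | (2Z,4Z)-1-(tert-butyldimethylsilyloxy) diene with C10 keto ester | CC(C)(C)[Si](C)(C)OC/C=C\C(C)=C/[C@H]1OC(=O)C(CS(=O)(=O)c2ccccc2)[C@@H]1[C@H](OC(=O)[C@@]3(C)O[C@H]3C)[C@@H](OC(=O)[C@H](C)CC)C(=O)C(=O)OC | intermediate
31 | C10 methylene analogue of 30 (methyl acrylate unit) | CC(C)(C)[Si](C)(C)OC/C=C\C(C)=C/[C@H]1OC(=O)C(CS(=O)(=O)c2ccccc2)[C@@H]1[C@H](OC(=O)[C@@]3(C)O[C@H]3C)[C@@H](OC(=O)[C@H](C)CC)C(=C)C(=O)OC | intermediate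
32 | (2Z,4Z)-dien-1-ol | OC/C=C\C(C)=C/[C@H]1OC(=O)C(CS(=O)(=O)c2ccccc2)[C@@H]1[C@H](OC(=O)[C@@]3(C)O[C@H]3C)[C@@H](OC(=O)[C@H](C)CC)C(=C)C(=O)OC | intermediate
33 | (2R,3S)-2,3-epoxy-(4Z)-en-1-ol | OC[C@H]1O[C@H]1/C(C)=C\[C@H]2OC(=O)C(CS(=O)(=O)c3ccccc3)[C@@H]2[C@H](OC(=O)[C@@]4(C)O[C@H]4C)[C@@H](OC(=O)[C@H](C)CC)C(=C)C(=O)OC | intermediate
34 | (2S,3S)-2,3-epoxy aldehyde (C1 formyl) | O=C[C@H]1O[C@H]1/C(C)=C\[C@H]2OC(=O)C(CS(=O)(=O)c3ccccc3)[C@@H]2[C@H](OC(=O)[C@@]4(C)O[C@H]4C)[C@@H](OC(=O)[C@H](C)CC)C(=C)C(=O)OC | intermediate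
35 | C1 vinyl cis-2,3-epoxide with C10 methylene ester (diene for ring closure) | C=C[C@H]1O[C@H]1/C(C)=C\[C@H]2OC(=O)C(CS(=O)(=O)c3ccccc3)[C@@H]2[C@H](OC(=O)[C@@]4(C)O[C@H]4C)[C@@H](OC(=O)[C@H](C)CC)C(=C)C(=O)OC | intermediate
36 | 13-(phenylsulfonyl)-11,13-dihydro derivative of the target (C11 epimers) | O=S(=O)(CC1C(=O)O[C@@H]2/C=C(/C)[C@@H]3O[C@@H]3/C=C(/C(=O)OC)[C@H](OC(=O)[C@H](C)CC)[C@@H](OC(=O)[C@@]3(C)O[C@H]3C)[C@@H]12)c1ccccc1 | intermediate
37 | CNP0485260.1 | C=C1C(=O)O[C@@H]2/C=C(/C)[C@@H]3O[C@@H]3/C=C(/C(=O)OC)[C@H](OC(=O)[C@H](C)CC)[C@@H](OC(=O)[C@@]3(C)O[C@H]3C)[C@@H]12 | target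

**Count**

Total: 28 steps (23 in the main line, 3 for acid 18, 2 for stannane 29). Longest linear sequence: 23 steps from benzoic acid (steps 1–9, 13–18, 21–28).

**Steps most likely to fail**

Step 27 (ring-closing metathesis). The alkylidene forms at the unhindered C1 alkene and may find a second molecule faster than it engages the hindered, electron-poor C10 methylene, so that dimers and oligomers form in place of the ten-membered ring. The fallback is a relay ring closure that sets out from 30 and returns at 36. Keto ester 30 is olefinated at C10 with the ylide from hex-5-enyltriphenylphosphonium bromide (NaHMDS, THF, −78 °C) in place of the methylenation, giving the C10 hex-5-enylidene ester F1 (either alkene geometry serves). The operations of steps 23 to 26 then give the relay dienol F2, the relay epoxy alcohol F3, the relay epoxy aldehyde F4 and the relay vinyl epoxide F5. With the same catalyst the terminal alkene of the pentenyl arm can also be engaged; it then expels cyclopentene and leaves the ruthenium carbene directly on C10, which only has to capture the monosubstituted C1 alkene within the same molecule to give 36.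

Step 18 (iodo-olefination beside the α-keto ester). The basic ylide may deprotonate C9 next to the C10 ketone, after which the enolate expels the C8 carboxylate, or the ylide may add to the ketone as well as to the aldehyde. The fallback carries C10 as an alcohol through the basic step; it sets out from 23 and returns at 30. After the periodate cleavage of step 17, NaBH4 is added to the same pot at 0 °C to give the C5,C10-diol F6 (primary C5 alcohol, secondary alcohol of the α-hydroxy ester, both C10 epimers). TEMPO with PhI(OAc)2 oxidises only the primary alcohol to the C5 aldehyde F7. The conditions of step 18 then give the Z-iodoalkene F8 and those of step 21 the silyloxy diene F9, and Dess–Martin oxidation of the C10 alcohol gives 30.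

Step 13 (displacement at C8). The axial triflate may lose triflic acid toward C9 through the antiperiplanar C9–H faster than the carboxylate displaces it, or the hindered hydroxyl may not be sulfonylated cleanly. The fallback activates both oxygens at once as a cyclic sulfate; it sets out from 10 and returns at 20. Diol 10 with SO2Cl2 and Et3N in CH2Cl2 at −78 °C gives the 8β,9β-cyclic sulfate F10. The caesium salt of 18 in DMF opens it at C8, the only carbon open to backside attack because C9 is neopentyl, to give with inversion the caesium 9β-sulfate of the 8α-epoxy ester F11. Catalytic H2SO4 with one equivalent of water in THF hydrolyses the sulfate to the 9β-alcohol F12, and acylation with acid chloride 12 and pyridine gives 20.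

**Further compounds**

F1 | step 27 | C10 hex-5-enylidene ester (relay analogue of 31) | CC(C)(C)[Si](C)(C)OC/C=C\C(C)=C/[C@H]1OC(=O)C(CS(=O)(=O)c2ccccc2)[C@@H]1[C@H](OC(=O)[C@@]3(C)O[C@H]3C)[C@@H](OC(=O)[C@H](C)CC)C(=CCCCC=C)C(=O)OC
F2 | step 27 | relay dienol | OC/C=C\C(C)=C/[C@H]1OC(=O)C(CS(=O)(=O)c2ccccc2)[C@@H]1[C@H](OC(=O)[C@@]3(C)O[C@H]3C)[C@@H](OC(=O)[C@H](C)CC)C(=CCCCC=C)C(=O)OC
F3 | step 27 | relay epoxy alcohol | OC[C@H]1O[C@H]1/C(C)=C\[C@H]2OC(=O)C(CS(=O)(=O)c3ccccc3)[C@@H]2[C@H](OC(=O)[C@@]4(C)O[C@H]4C)[C@@H](OC(=O)[C@H](C)CC)C(=CCCCC=C)C(=O)OC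
F4 | step 27 | relay epoxy aldehyde | O=C[C@H]1O[C@H]1/C(C)=C\[C@H]2OC(=O)C(CS(=O)(=O)c3ccccc3)[C@@H]2[C@H](OC(=O)[C@@]4(C)O[C@H]4C)[C@@H](OC(=O)[C@H](C)CC)C(=CCCCC=C)C(=O)OC
F5 | step 27 | relay vinyl epoxide | C=C[C@H]1O[C@H]1/C(C)=C\[C@H]2OC(=O)C(CS(=O)(=O)c3ccccc3)[C@@H]2[C@H](OC(=O)[C@@]4(C)O[C@H]4C)[C@@H](OC(=O)[C@H](C)CC)C(=CCCCC=C)C(=O)OC
F6 | step 18 | C5,C10-diol (C5 primary alcohol, C10 α-hydroxy ester, C10 epimers) | OC[C@H]1OC(=O)C(CS(=O)(=O)c2ccccc2)[C@@H]1[C@H](OC(=O)[C@@]3(C)O[C@H]3C)[C@@H](OC(=O)[C@H](C)CC)C(O)C(=O)OC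
F7 | step 18 | C5 aldehyde with C10 α-hydroxy ester | O=C[C@H]1OC(=O)C(CS(=O)(=O)c2ccccc2)[C@@H]1[C@H](OC(=O)[C@@]3(C)O[C@H]3C)[C@@H](OC(=O)[C@H](C)CC)C(O)C(=O)OC
F8 | step 18 | Z-iodoalkene with C10 α-hydroxy ester | C/C(I)=C/[C@H]1OC(=O)C(CS(=O)(=O)c2ccccc2)[C@@H]1[C@H](OC(=O)[C@@]3(C)O[C@H]3C)[C@@H](OC(=O)[C@H](C)CC)C(O)C(=O)OC
F9 | step 18 | silyloxy diene with C10 α-hydroxy ester | CC(C)(C)[Si](C)(C)OC/C=C\C(C)=C/[C@H]1OC(=O)C(CS(=O)(=O)c2ccccc2)[C@@H]1[C@H](OC(=O)[C@@]3(C)O[C@H]3C)[C@@H](OC(=O)[C@H](C)CC)C(O)C(=O)OC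
F10 | step 13 | 8β,9β-cyclic sulfate of 10 | O=C1O[C@H]2[C@H](C#C[Si](C)(C)C)[C@H]3OS(=O)(=O)O[C@H]3[C@@]14OC(C)(C)O[C@H]24
F11 | step 13 | caesium 9β-sulfate of the 8α-epoxy ester | O=C1O[C@H]2[C@H](C#C[Si](C)(C)C)[C@H](OC(=O)[C@@]3(C)O[C@H]3C)[C@@H](OS(=O)(=O)[O-])[C@@]14OC(C)(C)O[C@H]24.[Cs+]
F12 | step 13 | 9β-alcohol of the 8α-epoxy ester | O=C1O[C@H]2[C@H](C#C[Si](C)(C)C)[C@H](OC(=O)[C@@]3(C)O[C@H]3C)[C@@H](O)[C@@]14OC(C)(C)O[C@H]24
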